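**Retrosynthetic overview**

1. The 6α-OH / C7=C8 / C12HO array is the E1cB-opened form of a β,γ-epoxy aldehyde, so the target goes back to a 6α,7α-epoxy-11,12-diol (twofold Swern oxidation with in-flask epoxide opening) and from there to a Δ6-octalin that carries C11 on C9 and C12 on C8.
2. The Δ6-octalin is disconnected by an intramolecular Diels–Alder reaction of an acyclic trienal: C8–C9 and C5–C10 form in one operation, so rings A and B arise together (ring B is closed by C8–C9) and C5, C9 and C10 are set from the single stereocentre C1.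
3. Enabling feature: the six carbons of ring B map onto a diene (C5=C6–C7=C8, C12 on C8) and an enal dienophile (C9=C10, C11 as CHO, methyl on C10), while C1–C4 of ring A with the C4 gem-dimethyl group are a four-carbon tether from C10 to C5, and the acyloxy carbon C1 is allylic to the dienophile.
4. The trienal comes from C1–C2 bond formation by catalytic enantioselective addition of a dialkylzinc (hydroboration/boron–zinc exchange of a trienyl silyl ether) to (2E)-4,4-dimethoxy-2-methylbut-2-enal, then esterification with (E)-4-methoxycinnamic acid and acetal hydrolysis.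
5. Ring order: no carbocycle before step 9; rings A and B together in step 9; the triene comes from prenyl chloride by γ-formylation and vinylogous Horner–Wadsworth–Emmons olefination.

Key step: step 9

Remark: drimane numbering is used for all compounds (decalin C1–C10, C11 on C9, C12 on C8, gem-dimethyl on C4, methyl on C10); β is the face of the C10 methyl group, α the opposite face.

**Route**

Step 1
Reactants: 1 prenyl chloride (1-chloro-3-methylbut-2-ene)
Product: 3 2,2-dimethylbut-3-enal, via prenylmagnesium chloride 2 (not isolated)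
Conditions: Mg, THF, 0 °C; DMF, −20 °C → rt; aq. HCl
Reagents that add atoms: N,N-dimethylformamide (DMF), CN(C)C=O
Why: Allylic Grignard reagents attack carbonyl electrophiles at the γ-carbon through a six-membered SE2′ transition state, so Bouveault formylation of the prenyl reagent should give the α-quaternary β,γ-unsaturated aldehyde that holds C2–C5 and the C4 gem-dimethyl group.

Step 2
Reactants: 3 2,2-dimethylbut-3-enal; 4 triethyl 4-phosphonocrotonate
Product: 5 ethyl (2E,4E)-6,6-dimethylocta-2,4,7-trienoate
Conditions: LiN(SiMe3)2, THF, −78 °C → rt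
Reagents that add atoms: none
Why: Vinylogous Horner–Wadsworth–Emmons olefination of the non-enolisable aldehyde should give the E,E-dienoate, the new C5=C6 bond being E as usual for a stabilised phosphonate anion.

Step 3
Reactants: 5 ethyl (2E,4E)-6,6-dimethylocta-2,4,7-trienoate
Product: 6 (2E,4E)-6,6-dimethylocta-2,4,7-trien-1-ol
Conditions: i-Bu2AlH (2.2 equiv), CH2Cl2, −78 → 0 °C; aq. potassium sodium tartrate
Reagents that add atoms: none
Why: The aluminium hydride reduces the conjugated ester in 1,2-fashion to the dienyl alcohol (C12–OH) without touching the alkenes, which turns the electron-poor dienoate into a diene fit for a normal-demand cycloaddition.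

Step 4
Reactants: 6 (2E,4E)-6,6-dimethylocta-2,4,7-trien-1-ol
Product: 7 tert-butyl{[(2E,4E)-6,6-dimethylocta-2,4,7-trien-1-yl]oxy}dimethylsilane
Conditions: TBSCl, imidazole, CH2Cl2, 0 °C → rt
Reagents that add atoms: tert-butyldimethylsilyl chloride (TBSCl), CC(C)(C)[Si](C)(C)Cl
Why: Standard silylation protects the primary allylic alcohol as a group that tolerates organozinc reagents, Lewis acid and peracid and is removed by fluoride near the end.

Step 5
Reactants: 8 2,2-dimethoxyacetaldehyde; 9 2-(triphenylphosphoranylidene)propanal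
Product: 10 (2E)-4,4-dimethoxy-2-methylbut-2-enal
Conditions: CH2Cl2, rt (8 extracted from its aqueous solution and dried)
Reagents that add atoms: none
Why: Wittig olefination with the stabilised α-methyl formyl ylide is E-selective and should give the five-carbon enal that holds C1 (as CHO), C10 with its methyl group, C9 and C11 (as acetal) in the geometry that later places the C10 methyl and the C9 formyl group cis.

Step 6
Reactants: 7 tert-butyl{[(2E,4E)-6,6-dimethylocta-2,4,7-trien-1-yl]oxy}dimethylsilane; 10 (2E)-4,4-dimethoxy-2-methylbut-2-enal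
Product: 13 (2E,4R,8E,10E)-12-{[tert-butyl(dimethyl)silyl]oxy}-1,1-dimethoxy-3,7,7-trimethyldodeca-2,8,10-trien-4-ol, via alkyldiethylborane 11 (not isolated), via dialkylzinc 12 (not isolated)
Conditions: Et2BH (from BH3·SMe2 + 2 Et3B), Et2O, 0 °C → rt; Et2Zn, 0 °C, then volatiles removed in vacuo; 10 (limiting), Ti(OiPr)4, (1S,2S)-1,2-bis(trifluoromethanesulfonamido)cyclohexane (8 mol %), toluene, −20 °C
Reagents that add atoms: none
Why: Diethylborane should hydroborate the monosubstituted vinyl group in preference to the hindered conjugated diene, boron–zinc exchange gives the dialkylzinc, and the Ti(OiPr)4/bis(sulfonamide)-catalysed 1,2-addition to the α-branched enal should set C1 as R by Re-face attack, the sense expected for the (1S,2S)-ligand by analogy with the Si-face additions of its antipode.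

Step 7
Reactants: 13 allylic alcohol; 14 (E)-4-methoxycinnamic acid
Product: 15 (2E,4R,8E,10E)-12-{[tert-butyl(dimethyl)silyl]oxy}-1,1-dimethoxy-3,7,7-trimethyldodeca-2,8,10-trien-4-yl (2E)-3-(4-methoxyphenyl)prop-2-enoate
Conditions: DCC, DMAP (cat.), CH2Cl2, 0 °C → rt
Reagents that add atoms: none
Why: Steglich esterification should acylate the unhindered secondary allylic alcohol with retention at C1 and without harm to the acetal or silyl ether, so the cinnamate is in place before any hindered decalin alcohol exists.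

Step 8
Reactants: 15 cinnamate acetal
Product: 16 (2E,4R,8E,10E)-12-{[tert-butyl(dimethyl)silyl]oxy}-3,7,7-trimethyl-1-oxododeca-2,8,10-trien-4-yl (2E)-3-(4-methoxyphenyl)prop-2-enoate
Conditions: PPTS (cat.), acetone/H2O 9:1, rt
Reagents that add atoms: water, O
Why: The allylic dimethyl acetal hydrolyses through a conjugated oxocarbenium ion under mild acid catalysis that spares the silyl ether and the ester, which unmasks the E-enal dienophile.

Step 9
Reactants: 16 trienal
Product: 17 12-{[tert-butyl(dimethyl)silyl]oxy}-1β-[(E)-4-methoxycinnamoyloxy]drim-6-en-11-al (5α-H, 8β-CH2OTBS, 9β-CHO, 10β-CH3)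
Conditions: Me2AlCl (2.5 equiv), CH2Cl2, −78 → −20 °C
Reagents that add atoms: none
Why: Me2AlCl bound to the formyl oxygen lowers the LUMO of the enal, and the 1,7,9-decatriene should undergo a concerted but asynchronous normal-demand [4π+2π] cycloaddition in which the bond from the enal β-carbon C10 to C5 is more advanced and the C8–C9 bond completes ring B. The closest known reaction type is the Lewis acid-promoted type 1 intramolecular Diels–Alder reaction of 2,7,9-decatrienals and -trienoates to trans-fused octalins. Ring B closes as the new cyclohexene (bonds C8–C9 and C5–C10, alkene C6=C7) and ring A closes through the same C5–C10 bond with the four-carbon tether C1–C4 in a chair. Suprafacial addition to the E-enal fixes the cis relation of the C10 methyl and the C9 formyl group, the endo orientation of the complexed formyl group with the tether exo gives the trans ring fusion at C5/C10, and the E,E-diene sets C8 (erased in step 13). The π-face is chosen by the C1 stereocentre, whose cinnamoyloxy group should sit equatorial on the chair tether, anti to the forming C5–C10 bond as in the Felkin–Anh model and free of 1,3-diaxial contacts, which makes it β and cis to the C10 methyl. The step needs endo, facial and chemoselectivity; the Lewis acid with a single E-activating group, the C1 centre with the gem-dimethyl-biased chair tether, and the poor dienophilicity and unfavourable eight-membered tethering of the cinnamate alkene should secure them.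

Step 10
Reactants: 17 Diels–Alder adduct
Product: 18 12-{[tert-butyl(dimethyl)silyl]oxy}-1β-[(E)-4-methoxycinnamoyloxy]drim-6-en-11-ol
Conditions: NaBH4, CeCl3·7H2O, MeOH/THF, −40 °C
Reagents that add atoms: none
Why: Luche-type reduction should convert the epimerisable C9 aldehyde chemoselectively into the primary alcohol at low temperature and low basicity, which leaves the cinnamate untouched and disfavours acyl migration from O1 to O11.

Step 11
Reactants: 18 homoallylic alcohol
Product: 19 6α,7α-epoxy-12-{[tert-butyl(dimethyl)silyl]oxy}-1β-[(E)-4-methoxycinnamoyloxy]drimane-11-ol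
Conditions: mCPBA, NaHCO3, CH2Cl2, 0 °C
Reagents that add atoms: 3-chloroperoxybenzoic acid (mCPBA), O=C(OO)c1cccc(Cl)c1
Why: Prilezhaev epoxidation should occur at the only electron-rich non-conjugated alkene and from the α-face, because the β-face of C6=C7 is shielded by the axial C10 and C4 methyl groups and by the pseudo-axial C8 silyloxymethyl group, which sets the 6α-oxygen.

Step 12
Reactants: 19 epoxy silyl ether
Product: 20 6α,7α-epoxy-1β-[(E)-4-methoxycinnamoyloxy]drimane-11,12-diol
Conditions: Bu4NF, AcOH (1:1), THF, 0 °C → rt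
Reagents that add atoms: none
Why: Buffered fluoride should cleave the primary silyl ether without opening the epoxide or promoting ester migration, giving the 11,12-diol.

Step 13
Reactants: 20 epoxy diol
Product: 22 1β-[(E)-4-methoxycinnamoyloxy]-6α-hydroxydrim-7-ene-11,12-dial (target), via epoxy dialdehyde 21 (not isolated)
Conditions: (COCl)2, DMSO, CH2Cl2, −78 °C; Et3N, −78 → 0 °C
Reagents that add atoms: none
Why: Swern activation turns both primary alcohols into alkoxysulfonium salts before any carbonyl exists (which avoids lactol and lactone formation), and after Et3N releases the dialdehyde the same base should trigger E1cB opening of the β,γ-epoxy aldehyde at C8–H to give the C7=C8 enal and the 6α-hydroxyl with retention at C6, as in the known conversion of β,γ-epoxy aldehydes into γ-hydroxy enals.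

**Compound list**

1 | 1-chloro-3-methylbut-2-ene (prenyl chloride) | CC(C)=CCCl | starting material
2 | (3-methylbut-2-en-1-yl)magnesium chloride | CC(C)=CC[Mg]Cl | intermediate
3 | 2,2-dimethylbut-3-enal | O=CC(C)(C)C=C | intermediate
4 | triethyl 4-phosphonocrotonate [ethyl (2E)-4-(diethoxyphosphoryl)but-2-enoate] | CCOC(=O)/C=C/CP(=O)(OCC)OCC | starting material
5 | ethyl (2E,4E)-6,6-dimethylocta-2,4,7-trienoate | CCOC(=O)/C=C/C=C/C(C)(C)C=C | intermediate
6 | (2E,4E)-6,6-dimethylocta-2,4,7-trien-1-ol | OC/C=C/C=C/C(C)(C)C=C | intermediate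
7 | tert-butyl{[(2E,4E)-6,6-dimethylocta-2,4,7-trien-1-yl]oxy}dimethylsilane | CC(C)(C)[Si](C)(C)OC/C=C/C=C/C(C)(C)C=C | intermediate
8 | 2,2-dimethoxyacetaldehyde | COC(OC)C=O | starting material
9 | 2-(triphenylphosphoranylidene)propanal | CC(C=O)=P(c1ccccc1)(c1ccccc1)c1ccccc1 | starting material
10 | (2E)-4,4-dimethoxy-2-methylbut-2-enal | O=C/C(C)=C/C(OC)OC | intermediate
11 | [(4E,6E)-8-{[tert-butyl(dimethyl)silyl]oxy}-3,3-dimethylocta-4,6-dien-1-yl]diethylborane | CCB(CC)CCC(C)(C)/C=C/C=C/CO[Si](C)(C)C(C)(C)C | intermediate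
12 | bis[(4E,6E)-8-{[tert-butyl(dimethyl)silyl]oxy}-3,3-dimethylocta-4,6-dien-1-yl]zinc | CC(C)(C)[Si](C)(C)OC/C=C/C=C/C(C)(C)CC[Zn]CCC(C)(C)/C=C/C=C/CO[Si](C)(C)C(C)(C)C | intermediate
13 | (2E,4R,8E,10E)-12-{[tert-butyl(dimethyl)silyl]oxy}-1,1-dimethoxy-3,7,7-trimethyldodeca-2,8,10-trien-4-ol | O[C@H](CCC(C)(C)/C=C/C=C/CO[Si](C)(C)C(C)(C)C)/C(C)=C/C(OC)OC | intermediate
14 | (2E)-3-(4-methoxyphenyl)prop-2-enoic acid [(E)-4-methoxycinnamic acid] | COc1ccc(/C=C/C(=O)O)cc1 | starting material
15 | (2E,4R,8E,10E)-12-{[tert-butyl(dimethyl)silyl]oxy}-1,1-dimethoxy-3,7,7-trimethyldodeca-2,8,10-trien-4-yl (2E)-3-(4-methoxyphenyl)prop-2-enoate | COc1ccc(/C=C/C(=O)O[C@H](CCC(C)(C)/C=C/C=C/CO[Si](C)(C)C(C)(C)C)/C(C)=C/C(OC)OC)cc1 | intermediate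
16 | (2E,4R,8E,10E)-12-{[tert-butyl(dimethyl)silyl]oxy}-3,7,7-trimethyl-1-oxododeca-2,8,10-trien-4-yl (2E)-3-(4-methoxyphenyl)prop-2-enoate | COc1ccc(/C=C/C(=O)O[C@H](CCC(C)(C)/C=C/C=C/CO[Si](C)(C)C(C)(C)C)/C(C)=C/C=O)cc1 | intermediate
17 | 12-{[tert-butyl(dimethyl)silyl]oxy}-1β-[(E)-4-methoxycinnamoyloxy]drim-6-en-11-al (trans-fused; 5α-H, 8β-CH2OTBS, 9β-CHO, 10β-CH3) | COc1ccc(/C=C/C(=O)O[C@@H]2CCC(C)(C)[C@@H]3C=C[C@H](CO[Si](C)(C)C(C)(C)C)[C@H](C=O)[C@@]23C)cc1 | intermediate
18 | 12-{[tert-butyl(dimethyl)silyl]oxy}-1β-[(E)-4-methoxycinnamoyloxy]drim-6-en-11-ol | COc1ccc(/C=C/C(=O)O[C@@H]2CCC(C)(C)[C@@H]3C=C[C@H](CO[Si](C)(C)C(C)(C)C)[C@H](CO)[C@@]23C)cc1 | intermediate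
19 | 6α,7α-epoxy-12-{[tert-butyl(dimethyl)silyl]oxy}-1β-[(E)-4-methoxycinnamoyloxy]drimane-11-ol (8β-CH2OTBS, 9β-CH2OH) | COc1ccc(/C=C/C(=O)O[C@@H]2CCC(C)(C)[C@@H]3[C@H]4O[C@H]4[C@H](CO[Si](C)(C)C(C)(C)C)[C@H](CO)[C@@]23C)cc1 | intermediate
20 | 6α,7α-epoxy-1β-[(E)-4-methoxycinnamoyloxy]drimane-11,12-diol | COc1ccc(/C=C/C(=O)O[C@@H]2CCC(C)(C)[C@@H]3[C@H]4O[C@H]4[C@H](CO)[C@H](CO)[C@@]23C)cc1 | intermediate
21 | 6α,7α-epoxy-1β-[(E)-4-methoxycinnamoyloxy]drimane-11,12-dial (8β-CHO, 9β-CHO) | COc1ccc(/C=C/C(=O)O[C@@H]2CCC(C)(C)[C@@H]3[C@H]4O[C@H]4[C@H](C=O)[C@H](C=O)[C@@]23C)cc1 | intermediate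
22 | 1β-[(E)-4-methoxycinnamoyloxy]-6α-hydroxydrim-7-ene-11,12-dial (CNP0283080.1) | COc1ccc(/C=C/C(=O)O[C@@H]2CCC(C)(C)[C@@H]3[C@@H](O)C=C(C=O)[C@H](C=O)[C@@]23C)cc1 | target

**Step count and risks**

Total step count: 13. Longest linear sequence: 12 steps (steps 1–4 and 6–13 from prenyl chloride); step 5 is a one-step branch.

Steps most likely to fail:

Step 9. The β,β-disubstituted enal may be too slow a dienophile towards the neopentyl-type diene terminus. Lewis acid-induced ionisation of the dienylic silyl ether, or loss of endo and facial selectivity at the higher temperature then needed, could take over. The fallback sets out from 15 and comes back at 17. The acetal 15 is ionised with catalytic TMSOTf (2,6-di-tert-butyl-4-methylpyridine, CH2Cl2, −78 °C) to the 1-methoxyallyl cation, a far stronger dienophile, and a cationic intramolecular [4+2] cycloaddition of the kind known for α,β-unsaturated acetals should return the cycloadduct as the C11 dimethyl acetal F1. PPTS in wet acetone then hydrolyses it to 17.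

Step 13. Once both formyl groups are present, the amine base may epimerise C9 to the axial aldehyde. The freshly liberated 6-hydroxyl may be captured or oxidised by residual activated DMSO, and incomplete activation of the diol would lead to lactol and lactone formation. The fallback sets out from 17 and comes back at 22. It keeps C11 at the aldehyde level but masked, so that C9 is not enolisable during the base step and no double oxidation is needed. The aldehyde of 17 is converted (HC(OMe)3, PPTS, MeOH) into the dimethyl acetal F1. Epoxidation (mCPBA, NaHCO3) gives the 6α,7α-epoxide F2, and buffered Bu4NF gives the primary alcohol F3. Dess–Martin periodinane (NaHCO3, CH2Cl2) gives the epoxy aldehyde F4, which is not isolated and is opened with Et3N to the γ-hydroxy enal acetal F5. Mild hydrolysis (PPTS, acetone/H2O) releases the C11 aldehyde to give 22.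

Step 6. Hydroboration may not discriminate fully between the vinyl group and the diene, boron–zinc exchange may be incomplete, or the addition to an acetal-bearing α-methyl enal may give low enantioselectivity. The fallback sets out from 7 and comes back at 13. Hydroboration with 9-borabicyclo[3.3.1]nonane and oxidation (NaOH, H2O2) gives the primary alcohol F6, and an Appel reaction (PPh3, I2, imidazole) gives the iodide F7. Iodine–lithium exchange (t-BuLi, Et2O, −78 °C) and addition to aldehyde 10 give the racemic allylic alcohol F8, which MnO2 oxidises to the enone F9. Corey–Bakshi–Shibata reduction ((S)-2-methyl-CBS-oxazaborolidine, BH3·SMe2) of this α-methyl enone should give 13 under reagent control.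

Further compounds

F1 | step 9 | 12-{[tert-butyl(dimethyl)silyl]oxy}-1β-[(E)-4-methoxycinnamoyloxy]drim-6-en-11-al dimethyl acetal | COc1ccc(/C=C/C(=O)O[C@@H]2CCC(C)(C)[C@@H]3C=C[C@H](CO[Si](C)(C)C(C)(C)C)[C@H](C(OC)OC)[C@@]23C)cc1
F2 | step 13 | 6α,7α-epoxy-12-{[tert-butyl(dimethyl)silyl]oxy}-1β-[(E)-4-methoxycinnamoyloxy]drimane-11-al dimethyl acetal | COc1ccc(/C=C/C(=O)O[C@@H]2CCC(C)(C)[C@@H]3[C@H]4O[C@H]4[C@H](CO[Si](C)(C)C(C)(C)C)[C@H](C(OC)OC)[C@@]23C)cc1
F3 | step 13 | 6α,7α-epoxy-12-hydroxy-1β-[(E)-4-methoxycinnamoyloxy]drimane-11-al dimethyl acetal | COc1ccc(/C=C/C(=O)O[C@@H]2CCC(C)(C)[C@@H]3[C@H]4O[C@H]4[C@H](CO)[C@H](C(OC)OC)[C@@]23C)cc1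
F4 | step 13 | 6α,7α-epoxy-1β-[(E)-4-methoxycinnamoyloxy]drimane-11,12-dial 11-(dimethyl acetal) | COc1ccc(/C=C/C(=O)O[C@@H]2CCC(C)(C)[C@@H]3[C@H]4O[C@H]4[C@H](C=O)[C@H](C(OC)OC)[C@@]23C)cc1
F5 | step 13 | 6α-hydroxy-1β-[(E)-4-methoxycinnamoyloxy]drim-7-ene-11,12-dial 11-(dimethyl acetal) | COc1ccc(/C=C/C(=O)O[C@@H]2CCC(C)(C)[C@@H]3[C@@H](O)C=C(C=O)[C@H](C(OC)OC)[C@@]23C)cc1
F6 | step 6 | (4E,6E)-8-{[tert-butyl(dimethyl)silyl]oxy}-3,3-dimethylocta-4,6-dien-1-ol | OCCC(C)(C)/C=C/C=C/CO[Si](C)(C)C(C)(C)C
F7 | step 6 | tert-butyl{[(2E,4E)-8-iodo-6,6-dimethylocta-2,4-dien-1-yl]oxy}dimethylsilane | ICCC(C)(C)/C=C/C=C/CO[Si](C)(C)C(C)(C)C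
F8 | step 6 | racemic (2E,8E,10E)-12-{[tert-butyl(dimethyl)silyl]oxy}-1,1-dimethoxy-3,7,7-trimethyldodeca-2,8,10-trien-4-ol | OC(CCC(C)(C)/C=C/C=C/CO[Si](C)(C)C(C)(C)C)/C(C)=C/C(OC)OC
F9 | step 6 | (2E,8E,10E)-12-{[tert-butyl(dimethyl)silyl]oxy}-1,1-dimethoxy-3,7,7-trimethyldodeca-2,8,10-trien-4-one | O=C(CCC(C)(C)/C=C/C=C/CO[Si](C)(C)C(C)(C)C)/C(C)=C/C(OC)OC
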